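The vessel sets how long target stays in the mixture: 25 h in delta, 250 h in alpha, from the same charge.

| flask | substrate | reagent | transfer agent | initiator | remark | time |
|---|---|---|---|---|---|---|
| violet | 0.050 M | 0.075 M | 2.5 mM | 5 mM | run made earlier |  |
| ochre | 0.034 M | 0.075 M | 2.5 mM | 5 mM | run made earlier |  |
| grey | 0.075 M | 0.075 M | 2.5 mM | 5 mM | run made earlier |  |
| blue | 0.050 M | 0.15 M | 2.5 mM | 5 mM | run made earlier |  |
| alpha | 0.050 M | 0.0750 M | 2.50 mM | 5.0 mM | one stirred flow tank at steady state, fed with the mixture as stated, mean residence time 250 h |  |
| gamma | 0.050 M | 0.0750 M | 2.50 mM | 5.0 mM | one stirred flow tank at steady state, fed with the mixture as stated, mean residence time 25 h |  |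
| delta | 0.050 M | 0.0750 M | 2.50 mM | 5.0 mM | a closed flask charged with all of it at once and left for 25 h | 25 h |
| eta | 0.050 M (fed, over 20.0 h) | 0.0750 M | 2.50 mM | 5.0 mM | a stirred flask in which substrate is dosed at a steady rate over 20.0 h without added volume, worked up at 25 h | 25 h |

| run | time / h | target / % | side product A / % |
|---|---|---|---|
| violet | 2.00 | 5 | 0 |
| violet | 4.00 | 11 | 4 |
| violet | 8.00 | 19 | 4 |
| violet | 12.0 | 19 | 5 |
| violet | 25.0 | 26 | 5 |
| ochre | 1.33 | 11 | 3 |
| ochre | 2.50 | 10 | 0 |
| ochre | 4.00 | 13 | 2 |
| ochre | 8.00 | 21 | 7 |
| ochre | 15.0 | 33 | 6 |
| grey | 1.33 | 5 | 0 |
| grey | 2.50 | 6 | 2 |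
| grey | 4.00 | 6 | 4 |
| grey | 8.00 | 13 | 0 |
| grey | 15.0 | 15 | 3 |
| blue | 1.33 | 8 | 2 |
| blue | 2.50 | 11 | 0 |
| blue | 4.00 | 15 | 2 |
| blue | 8.00 | 20 | 1 |
| blue | 15.0 | 31 | 6 |

(standard deviation of a reading: 2 percentage points)

- percentages count the substrate that a species holds: one side product B counts as two
- the stated concentrations are those of everything mixed, before any reaction; amounts are the same in each set-up
- the numbers in the tables scatter by 2 percentage points (one standard deviation)
- the feed brings no volume worth counting
- the earlier runs were made in a closed, stirred flask

* the set-up with the highest share of target in all that became target or side product A or side product B, at the outlet or at the end ("none" if the first two lie within 2 percentage points) (alpha / gamma / delta / eta / none)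
* share of target in all that became target or side product A or side product B, at the outlet or at the end, alpha
* share of target in all that became target or side product A or side product B, at the outlet or at the end, gamma
* share of target in all that became target or side product A or side product B, at the outlet or at the end, delta
* share of target in all that became target or side product A or side product B, at the outlet or at the end, eta

1. My bench rule was to take the last reading and divide target by target plus side product A. At 25.0 h the violet run gave a share (the selectivity) of 83.9%, a reading with the scatter of 2 percentage points in each term.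

2. The rule has a gap: the tables have no column for side product B, and the asked share counts it, each one as two.

3. One hint pointed to a loss of target that grows with substrate. Between 8.00 h and 15.0 h, c(target) rose by 4.08 mM in the ochre run but by 1.50 mM in the grey run, although grey held more substrate. With this scatter it stayed a hint.

4. The violet run had reached 73.1% of its last target reading by 8.00 h, so I took that as the making time. Target made by then stands in the mixture afterwards. For alpha, stay over making time is 31.2, and I call this ratio the hold ratio.

5. Here the rule reaches its border. Delta has a hold ratio of 3.12, inside the readings, but alpha's stay is ten times the last violet reading. In eta, the last substrate dosed has a hold ratio of 0.625.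

6. So I ranked by hold ratio: eta first, delta next, alpha last.

7. The forecast differed from my ranking, putting alpha first with 76%, then 72% for gamma, 68% for eta and 66% for delta, and it noted: “These B values are uncertain.”

    initiator → 2 initiating radical (k = 0.0630 h⁻¹)
    substrate + initiating radical → capped initiator + first chain carrier (k = 1.30 × 10⁷ L mol⁻¹ h⁻¹)
    reagent + first chain carrier → target + second chain carrier (k = 1.00 × 10⁶ L mol⁻¹ h⁻¹)
    substrate + second chain carrier → by-product + first chain carrier (k = 5.70 × 10⁵ L mol⁻¹ h⁻¹)
    transfer agent + first chain carrier → side product A + idle radical (kL = 6.60 × 10⁶ L mol⁻¹ h⁻¹)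
    2 idle radical → ended radicals (k = 3.00 × 10⁶ L mol⁻¹ s⁻¹)
    2 first chain carrier → ended chains A (k = 3.00 × 10⁷ L mol⁻¹ s⁻¹)
    2 second chain carrier → ended chains B (k = 7.90 × 10⁶ L mol⁻¹ s⁻¹)
    substrate + target → side product B (k = 2.00 L mol⁻¹ h⁻¹)

The simulation gave eta as best, with 39.4%, against 36.5% in delta, 31.1% in gamma and 15.0% in alpha. With the step from substrate and target to side product B acting by itself and the other concentrations as charged, target in delta has a half-life of 6.9 h, short against the 25 h. Alpha's 15.0% stands at a hold ratio of 31.2. Left until 250 h, the last substrate dosed in eta has a hold ratio of 28.8, and eta's share falls from 39.4% to 13.8%.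

(All runs were generated by integration with constants of no real substance; noise was put on by code.)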